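Slowness is what these runs show first: L falls ever more slowly although X is charged in excess, so the question is where L stops.

| setting | Saturday's | Sunday's | beta | eta |
|---|---|---|---|---|
| L | 0.30 M | 0.30 M | 0.30 M | 0.30 M |
| X | 1.1 equiv | 1.6 equiv | 2.00 equiv | 1.50 equiv |
| remark | run made earlier | run made earlier |  |  |
| time |  |  | 20 h | 20 h |

| run | time / h | L / % | G / % |
|---|---|---|---|
| Saturday's | 0.833 | 83.1 | 15.9 |
| Saturday's | 2.00 | 72.6 | 19.7 |
| Saturday's | 4.00 | 64.7 | 17.9 |
| Saturday's | 10.0 | 60.7 | 6.0 |
| Sunday's | 0.833 | 76.3 | 20.6 |
| Sunday's | 2.00 | 63.9 | 26.1 |
| Sunday's | 4.00 | 56.8 | 22.8 |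
| Sunday's | 10.0 | 50.1 | 8.1 |

(scatter of a reading: 0.5 percentage points)

- part of the L that has reacted at the end, beta
- part of the L that has reacted at the end, eta
- what raising the equivalents of X from its lowest to its highest value here does to the part of the L that has reacted (changes below 5 percentage points count as none) (it falls / no change / it rises)



I first ask which readings matter. The G readings do not enter, since the part reacted is one minus the fraction of L left. I expect the hours after the last reading to count for little. On Sunday's run, ln(charged L / L left) rose by 0.126 from 4.00 h to 10.0 h, at an hourly pace 2.82 times slower than in the interval before. I therefore allow the later hours that step divided by 4, 0.0314. Were this wrong by its whole size, the answer would shift by 1.6 percentage points. The last reading of Saturday's run, if off by 0.5 points, shifts my answer for beta by about 0.33 points. The charge of X counts more: L left at 10.0 h differs by 11 points between the two runs.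

The logarithms at that reading are 0.499 on Saturday's run and 0.691 on Sunday's, so they rise by 0.384 per equivalent. This is the reach per equivalent: the gain in ln(charged L / L left) from each further equivalent of X, at the same time and the same charge of L. Starting from Sunday's run and adding the tail, I get 58.4% reacted for beta and 49.5% for eta, a rise of 8.9 points from eta to beta.

The forecast says 60% (55% to 66%) for beta and 50% (46% to 55%) for eta, with “More X gives more conversion”.

The flasks give 57.2% for beta and 48.7% for eta, a change of 8.5 points: it rises. Their own reach, at the asked time, is 0.364 per equivalent. In eta, L + X → E + G uses X at 0.47 of the rate of 2 X → Z just after the start, and at 0.88 of it at 1.00 h. At the end of eta 0.34% of the charged X stands unbound, the X held in J not counted, against 51% of the charged L, and X, the limiting reagent, is the first to run out. With 2.50 equiv of X, otherwise as eta, my reach applied to eta's result gives 65.0% reacted; that flask gives 63.8%.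

    L + X → E + G (k = 2.70 × 10⁻⁴ M⁻¹ s⁻¹)
    X + E ⇌ J, settled at all times (K = 16000 M⁻¹)
    G → D (k = 6.70 × 10⁻⁵ s⁻¹)
    2 X → Z (k = 1.90 × 10⁻⁴ M⁻¹ s⁻¹)

(The readings were computed with made-up constants, and the scatter is random.)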